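**Retrosynthetic overview**
- Target ⇐ acetyl 8,9-dione + 4-methoxybenzaldehyde (aldol condensation last); the dione ⇐ acyloin by oxidation.
- The strategy rests on ring A (C5–C6–C7–C8–C9–C10): its C8–C9 bond joins two carbonyl carbons, C8 on cyclopropane carbon C7 and C9 on the quaternary aryl-ether carbon C10. It is cut by polarity reversal to a dialdehyde (carbene-catalysed intramolecular benzoin), so ring A closes last.
- Dialdehyde ⇐ dihydrobenzofuran: C1–aryl bond by aromatic Claisen rearrangement of an aryl cyclohexenylmethyl ether, C10–O bond by epoxide opening.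
- Ring B ⇐ intramolecular acylation of an alkyllithium by a cyclopropane-fused δ-lactone. This lactone is an oxa surrogate of ring A (O in place of C9) and relays the cyclopropane configuration to C4 and C5.
- Lactone ⇐ (1R,3S)-cis-chrysanthemic acid. Ring order: cyclopropane (chiral pool), temporary δ-lactone, ring B, dihydrofuran, ring A.

Key step: step 19

Remark: aristolane locants are used for all intermediates (C1–C10, C11 = CMe2 carbon; C8 is the carboxyl carbon of the chrysanthemic acid) and primed locants for the acetophenone ring; the three starting materials are assumed purchasable as the stated stereoisomers.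

**Step 1**
Reactants: 1 (1R,3S)-cis-chrysanthemic acid
Product: 2 cis-chrysanthemol
Conditions: LiAlH4, THF, 0 °C to rt
Reagents that add atoms: none
Why: Hydride reduction of the carboxylic acid to the primary alcohol leaves both cyclopropane stereocentres untouched.

**Step 2**
Reactants: 2 cis-chrysanthemol
Product: 3 bicyclic lactol (1S,5R)-6,6-dimethyl-3-oxabicyclo[3.1.0]hexan-2-ol
Conditions: O3, CH2Cl2–MeOH, −78 °C; then Me2S
Reagents that add atoms: ozone, [O-][O+]=O
Why: Ozonolysis with reductive work-up cleaves the trisubstituted alkene, and the cis hydroxy aldehyde is trapped as the five-membered lactol, which shields the epimerisable C6 centre.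

**Step 3**
Reactants: 3 bicyclic lactol
Product: 4 cis-[3-(2-methoxyethenyl)-2,2-dimethylcyclopropyl]methanol (E/Z mixture)
Conditions: Ph3P(CH2OMe)Cl (3 equiv), KOtBu, THF, 0 °C to rt
Reagents that add atoms: (methoxymethyl)triphenylphosphonium chloride, COC[P+](c1ccccc1)(c1ccccc1)c1ccccc1.[Cl-]
Why: Wittig reaction of the lactol through its open hydroxy-aldehyde form adds C10 as a methyl enol ether (one-carbon homologation) under conditions too mild to remove the cyclopropane α-hydrogen.

**Step 4**
Reactants: 4 hydroxy enol ether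
Product: 6 (1R,6S)-7,7-dimethyl-3-oxabicyclo[4.1.0]heptan-4-one, via δ-lactol 5 (not isolated)
Conditions: 1 M HCl, THF, rt; then TEMPO (cat.), PhI(OAc)2, CH2Cl2, rt
Reagents that add atoms: water, O
Why: Acid hydrolysis of the enol ether gives the homologous aldehyde, which closes on the C8 hydroxyl to the six-membered lactol, and nitroxyl-catalysed oxidation of a lactol to the lactone is routine.

**Step 5**
Reactants: 6 cyclopropane-fused δ-lactone
Product: 7 5-(1-hydroxyethyl) lactone (diastereomer mixture)
Conditions: LiN(iPr)2, THF, −78 °C; CH3CHO; aq. NH4Cl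
Reagents that add atoms: acetaldehyde, CC=O
Why: Aldol addition of the lactone lithium enolate (C5) to acetaldehyde; both new stereocentres are removed in step 6.

**Step 6**
Reactants: 7 5-(1-hydroxyethyl) lactone
Product: 9 (E)-5-ethylidene-7,7-dimethyl-3-oxabicyclo[4.1.0]heptan-4-one, via mesylate 8 (not isolated)
Conditions: MsCl, Et3N, CH2Cl2, 0 °C; then DBU, rt
Reagents that add atoms: none
Why: Mesylation and E1cB elimination give the conjugated alkylidene lactone as the thermodynamically preferred E isomer (methyl away from the carbonyl), the geometry that later fixes C4.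

**Step 7**
Reactants: 9 (E)-5-ethylidene lactone
Product: 11 5-methyl-5-[5-(tert-butyldimethylsilyloxy)pentan-2-yl] lactone (C5 methyl anti to the CMe2 bridge), via lithium enolate 10 (not isolated)
Conditions: [tBuMe2SiO(CH2)3]2CuLi (from the iodide, tBuLi and CuI), Et2O, −78 °C; then MeI, DMPU, −78 to 0 °C
Reagents that add atoms: lithium bis[3-(tert-butyldimethylsilyloxy)propyl]cuprate, [Li+].CC(C)(C)[Si](C)(C)OCCC[Cu-]CCCO[Si](C)(C)C(C)(C)C; iodomethane, CI
Why: Conjugate addition of the lithium dialkylcuprate to the exocyclic enoate and C-methylation of the resulting lactone enolate should both occur on the face opposite the CMe2 bridge of the bicyclo[4.1.0] lactone, which with the E-ethylidene geometry sets C4 and places the C5 methyl anti to the bridge, i.e. the C4 and C5 methyls cis as in the target.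

**Step 8**
Reactants: 11 silyloxypentyl lactone
Product: 12 primary alcohol
Conditions: Bu4NF, THF, 0 °C to rt
Reagents that add atoms: none
Why: Fluoride cleavage of the primary silyl ether; the hindered lactone with its quaternary α-carbon is inert.

**Step 9**
Reactants: 12 primary alcohol
Product: 13 primary iodide
Conditions: I2, PPh3, imidazole, CH2Cl2, 0 °C
Reagents that add atoms: iodine, II
Why: Appel-type iodination of the unhindered primary alcohol.

**Step 10**
Reactants: 13 primary iodide
Product: 16 hydroxy ketone 2-[cis-3-(hydroxymethyl)-2,2-dimethylcyclopropyl]-2,3-dimethylcyclohexanone, via alkyllithium 14 (not isolated), via lithium hemiketalate 15 (not isolated)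
Conditions: tBuLi (2.1 equiv), Et2O–pentane, −78 to −20 °C; aq. NH4Cl
Reagents that add atoms: none
Why: Iodine–lithium exchange outruns attack of tBuLi on the hindered lactone, and the primary alkyllithium (C1) then closes ring B by 6-exo-trig intramolecular nucleophilic acyl substitution at C10; the tetrahedral alkoxide survives until work-up, which prevents a second addition and releases the C8 hydroxyl.

**Step 11**
Reactants: 16 hydroxy ketone
Product: 17 tert-butyldiphenylsilyl ether
Conditions: tBuPh2SiCl, imidazole, DMF, rt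
Reagents that add atoms: tert-butylchlorodiphenylsilane, CC(C)(C)[Si](Cl)(c1ccccc1)c1ccccc1
Why: Silylation of the primary alcohol drains the open hydroxy-ketone form from its hemiketal equilibrium.

**Step 12**
Reactants: 17 silyl ether ketone
Product: 18 enol triflate (C10=C1)
Conditions: KN(SiMe3)2, THF, −78 °C; PhNTf2
Reagents that add atoms: N-phenylbis(trifluoromethanesulfonimide), O=S(=O)(N(c1ccccc1)S(=O)(=O)C(F)(F)F)C(F)(F)F
Why: The ketone can enolise only towards C1 because C5 is quaternary, so O-triflation of the potassium enolate gives a single enol triflate.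

**Step 13**
Reactants: 18 enol triflate
Product: 19 allylic alcohol (C9 hydroxymethyl on C10=C1)
Conditions: Pd(PPh3)4 (cat.), LiCl, Bu3SnCH2OH, 1,4-dioxane, 100 °C
Reagents that add atoms: (tributylstannyl)methanol, CCCC[Sn](CCCC)(CCCC)CO
Why: Stille coupling of the enol triflate with the hydroxymethylstannane installs C9 at the alcohol oxidation level.

**Step 14**
Reactants: 19 allylic alcohol; 20 2',6'-dihydroxy-4'-methoxyacetophenone (2 equiv)
Product: 21 aryl allyl ether
Conditions: PPh3, DIAD, THF, 0 °C to rt
Reagents that add atoms: none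
Why: Mitsunobu etherification of the primary allylic alcohol with one of the two equivalent phenols; the remaining phenol is deactivated by its hydrogen bond to the acetyl group, so mono-etherification is expected.

**Step 15**
Reactants: 21 aryl allyl ether
Product: 22 3'-C-(2-methylenecyclohexyl) phenol (aryl on C1 trans to the cyclopropyl group)
Conditions: PhNEt2, 185 °C, sealed tube
Reagents that add atoms: none
Why: Aromatic Claisen rearrangement to the only free ortho position (C3') forms the C1–aryl bond and the exocyclic C10=C9 alkene; the aryl group should be delivered to the C1 face opposite the cyclopropyl group, which allylic strain with the C10 substituent holds pseudoaxial on C5.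

**Step 16**
Reactants: 22 methylenecyclohexyl phenol
Product: 24 cis-fused 2-(hydroxymethyl)dihydrobenzofuran silyl ether, via spiro-epoxide 23 (not isolated)
Conditions: mCPBA, NaHCO3, CH2Cl2, 0 °C; then CSA (cat.), rt
Reagents that add atoms: 3-chloroperbenzoic acid, OOC(=O)c1cccc(Cl)c1
Why: Prilezhaev epoxidation of the 1,1-disubstituted alkene and acid-promoted 5-exo opening at the tertiary carbon C10 by the neighbouring phenol close the dihydrofuran; only the cis ring fusion is accessible, so the C1–aryl bond dictates C10 (O syn to the aryl group, C9 syn to the cyclopropyl group).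

**Step 17**
Reactants: 24 silyl ether
Product: 25 8,9-diol
Conditions: Bu4NF, THF, rt
Reagents that add atoms: none
Why: Fluoride cleavage of the silyl ether frees the C8 alcohol.

**Step 18**
Reactants: 25 8,9-diol
Product: 26 dialdehyde (cis-formylcyclopropyl on C5, formyl on C10)
Conditions: Dess–Martin periodinane (3 equiv), NaHCO3, CH2Cl2, 0 °C to rt
Reagents that add atoms: none
Why: Dess–Martin oxidation of both primary alcohols under buffered, non-basic conditions that should spare the chelated phenol and not epimerise the cis-formylcyclopropane.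

**Step 19**
Reactants: 26 dialdehyde
Product: 27 9-hydroxy-8-ketone (acyloin; ring A closed)
Conditions: 2-(pentafluorophenyl)-6,7-dihydro-5H-pyrrolo[2,1-c][1,2,4]triazol-2-ium tetrafluoroborate (15 mol %), iPr2NEt (15 mol %), THF (0.02 M, degassed), 40 °C
Reagents that add atoms: none
Why: The carbene from the triazolium salt adds to the cyclopropane aldehyde C8, the less encumbered one, and proton transfer gives the Breslow intermediate, whose nucleophilic C8 attacks the non-enolisable neopentyl aldehyde C9 before the catalyst is released; the closest known reaction type is the carbene-catalysed intramolecular benzoin cyclisation of 1,6-dialdehydes to 2-hydroxycyclohexanones. Ring A closes in a 6-exo-trig mode, the two carbonyl carbons being held in reach by the cis cyclopropane and by the syn arrangement of the C10 formyl group and the cyclopropyl group across the C5–C10 bond. The new carbinol centre C9 is set in the addition transition state but needs no control because step 20 removes it, and if the aldehydes exchanged roles the regioisomeric acyloin would give the same dione. The selectivity needed is intramolecular over intermolecular coupling, secured by the six-membered closure at high dilution; neither aldehyde can enter aldol chemistry since C10 is quaternary and C7 is a cyclopropane carbon. No ketyl radical is formed and the cyclopropane carries no acceptor group that would allow carbene-triggered ring opening, so it should survive, while the weak amine base limits epimerisation at C7.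

**Step 20**
Reactants: 27 acyloin
Product: 28 acetyl 8,9-dione
Conditions: Dess–Martin periodinane, CH2Cl2, rt
Reagents that add atoms: none
Why: Dess–Martin oxidation of the α-hydroxy ketone to the 1,2-diketone erases the C9 stereocentre; the dione can enolise only at a cyclopropane carbon.

**Step 21**
Reactants: 28 acetyl 8,9-dione; 29 4-methoxybenzaldehyde (3 equiv)
Product: 31 target chalcone CNP0121765.1, via aldol adduct 30 (not isolated)
Conditions: LiN(SiMe3)2 (2.2 equiv), THF, −78 °C; 29, −78 to 0 °C; aq. NH4Cl; then PPTS (cat.), CH2Cl2, rt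
Reagents that add atoms: none
Why: Claisen–Schmidt condensation via the phenoxide–enolate dianion with a non-nucleophilic amide base, so that no hydroxide or alkoxide can trigger a benzilic acid rearrangement of the dione; the 4-methoxybenzylic β-hydroxy ketone then loses water under mild acid to the E-enone, and the enolate cannot reach the dione of its own molecule, which lies on the far side of the furan oxygen.

**Compound list**
1 | (1R,3S)-cis-chrysanthemic acid | OC(=O)[C@@H]1[C@@H](C1(C)C)C=C(C)C | starting material
2 | cis-chrysanthemol, [(1R,3S)-2,2-dimethyl-3-(2-methylprop-1-enyl)cyclopropyl]methanol | OC[C@@H]1[C@@H](C1(C)C)C=C(C)C | intermediate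
3 | (1S,5R)-6,6-dimethyl-3-oxabicyclo[3.1.0]hexan-2-ol (lactol, both anomers) | O1C[C@@H]2[C@@H](C2(C)C)C1O | intermediate
4 | cis-[3-(2-methoxyethenyl)-2,2-dimethylcyclopropyl]methanol (E/Z mixture, ring configuration of 2) | OC[C@@H]1[C@@H](C1(C)C)C=COC | intermediate
5 | 7,7-dimethyl-3-oxabicyclo[4.1.0]heptan-4-ol (δ-lactol, both anomers) | O1C[C@@H]2[C@@H](C2(C)C)CC1O | intermediate (not isolated)
6 | (1R,6S)-7,7-dimethyl-3-oxabicyclo[4.1.0]heptan-4-one | O1C[C@@H]2[C@@H](C2(C)C)CC1=O | intermediate
7 | 5-(1-hydroxyethyl)-7,7-dimethyl-3-oxabicyclo[4.1.0]heptan-4-one (mixture at C5 and the carbinol carbon) | O1C[C@@H]2[C@@H](C2(C)C)C(C(C)O)C1=O | intermediate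
8 | methanesulfonate of 7 | O1C[C@@H]2[C@@H](C2(C)C)C(C(C)OS(C)(=O)=O)C1=O | intermediate (not isolated)
9 | (E)-5-ethylidene-7,7-dimethyl-3-oxabicyclo[4.1.0]heptan-4-one (ethylidene methyl syn to C6) | O1C[C@@H]2[C@@H](C2(C)C)/C(=C\C)C1=O | intermediate
10 | lithium enolate of the conjugate adduct (C4 set) | O1C[C@@H]2[C@@H](C2(C)C)C([C@H](C)CCCO[Si](C)(C)C(C)(C)C)=C1O[Li] | intermediate (not isolated)
11 | 5-methyl-5-[5-(tert-butyldimethylsilyloxy)pentan-2-yl]-7,7-dimethyl-3-oxabicyclo[4.1.0]heptan-4-one (C5 methyl anti to the CMe2 bridge, C4 as in the target) | O1C[C@@H]2[C@@H](C2(C)C)[C@@](C)([C@H](C)CCCO[Si](C)(C)C(C)(C)C)C1=O | intermediate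
12 | primary alcohol from 11 | O1C[C@@H]2[C@@H](C2(C)C)[C@@](C)([C@H](C)CCCO)C1=O | intermediate
13 | primary iodide from 12 | O1C[C@@H]2[C@@H](C2(C)C)[C@@](C)([C@H](C)CCCI)C1=O | intermediate
14 | primary alkyllithium (C1–Li) | O1C[C@@H]2[C@@H](C2(C)C)[C@@](C)([C@H](C)CCC[Li])C1=O | intermediate (not isolated)
15 | tricyclic lithium hemiketalate (ring B closed, C10 configuration open) | O1C[C@@H]2[C@@H](C2(C)C)[C@@]3(C)[C@H](C)CCCC13O[Li] | intermediate (not isolated)
16 | 2-[cis-3-(hydroxymethyl)-2,2-dimethylcyclopropyl]-2,3-dimethylcyclohexan-1-one (2- and 3-methyl cis; ring B with C10 ketone) | OC[C@@H]1[C@@H](C1(C)C)[C@@]2(C)[C@H](C)CCCC2=O | intermediate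
17 | tert-butyldiphenylsilyl ether of 16 | CC(C)(C)[Si](c1ccccc1)(c1ccccc1)OC[C@@H]1[C@@H](C1(C)C)[C@@]2(C)[C@H](C)CCCC2=O | intermediate
18 | enol triflate of 17 (C10=C1) | CC(C)(C)[Si](c1ccccc1)(c1ccccc1)OC[C@@H]1[C@@H](C1(C)C)[C@@]2(C)[C@H](C)CCC=C2OS(=O)(=O)C(F)(F)F | intermediate
19 | cyclohex-1-enylmethanol (C9 hydroxymethyl on C10=C1) | CC(C)(C)[Si](c1ccccc1)(c1ccccc1)OC[C@@H]1[C@@H](C1(C)C)[C@@]2(C)[C@H](C)CCC=C2CO | intermediate
20 | 2',6'-dihydroxy-4'-methoxyacetophenone | CC(=O)c1c(O)cc(OC)cc1O | starting material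
21 | 2'-O-(cyclohexenylmethyl) ether of 20 | CC(C)(C)[Si](c1ccccc1)(c1ccccc1)OC[C@@H]1[C@@H](C1(C)C)[C@@]2(C)[C@H](C)CCC=C2COc3cc(OC)cc(O)c3C(C)=O | intermediate
22 | 3'-(2-methylenecyclohexyl)-2',6'-dihydroxy-4'-methoxyacetophenone (aryl on C1 trans to cyclopropyl, cis to the C5 methyl) | CC(C)(C)[Si](c1ccccc1)(c1ccccc1)OC[C@@H]1[C@@H](C1(C)C)[C@@]2(C)[C@H](C)CC[C@H](c3c(O)c(C(C)=O)c(O)cc3OC)C2=C | intermediate
23 | spiro-epoxide of 22 (C10 epimers) | CC(C)(C)[Si](c1ccccc1)(c1ccccc1)OC[C@@H]1[C@@H](C1(C)C)[C@@]2(C)[C@H](C)CC[C@H](c3c(O)c(C(C)=O)c(O)cc3OC)C24CO4 | intermediate (not isolated)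
24 | cis-fused dihydrobenzofuran with C9 hydroxymethyl on C10 and C8 silyl ether | CC(=O)c2c(O)cc(OC)c3c2O[C@]2(CO)[C@@](C)([C@H]4[C@@H](CO[Si](c5ccccc5)(c5ccccc5)C(C)(C)C)C4(C)C)[C@H](C)CC[C@H]32 | intermediate
25 | 8,9-diol | CC(=O)c2c(O)cc(OC)c3c2O[C@]2(CO)[C@@](C)([C@H]4[C@@H](CO)C4(C)C)[C@H](C)CC[C@H]32 | intermediate
26 | dihydrobenzofuran 2-carbaldehyde with cis-formylcyclopropyl group on C5 (key-step precursor) | CC(=O)c2c(O)cc(OC)c3c2O[C@]2(C=O)[C@@](C)([C@H]4[C@@H](C=O)C4(C)C)[C@H](C)CC[C@H]32 | intermediate
27 | 9-hydroxy-8-ketone (drawn with 9-OH syn to the C10–O bond; the 9-epimer serves equally) | CC(=O)c2c(O)cc(OC)c3c2O[C@]24[C@H](O)C(=O)[C@@H]5[C@@H](C5(C)C)[C@@]2(C)[C@H](C)CC[C@H]34 | intermediate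
28 | acetyl 8,9-dione | CC(=O)c2c(O)cc(OC)c3c2O[C@]24C(=O)C(=O)[C@@H]5[C@@H](C5(C)C)[C@@]2(C)[C@H](C)CC[C@H]34 | intermediate
29 | 4-methoxybenzaldehyde | COc1ccc(C=O)cc1 | starting material
30 | β-hydroxy ketone (aldol adduct, carbinol epimers) | COc1ccc(C(O)CC(=O)c2c(O)cc(OC)c3c2O[C@]24C(=O)C(=O)[C@@H]5[C@@H](C5(C)C)[C@@]2(C)[C@H](C)CC[C@H]34)cc1 | intermediate (not isolated)
31 | CNP0121765.1 | COc1ccc(/C=C/C(=O)c2c(O)cc(OC)c3c2O[C@]24C(=O)C(=O)[C@@H]5[C@@H](C5(C)C)[C@@]2(C)[C@H](C)CC[C@H]34)cc1 | target

**Step count and risks**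
Total step count: 21. Longest linear sequence: 21 steps (1 to 31); 20 enters at step 14 and 29 at step 21.

Steps most likely to fail:

1. Step 19. The carbene may add only sluggishly or reversibly to the two hindered aldehydes, or the Breslow intermediate may be diverted into redox lactonisation (hydride transfer between the aldehydes) or epimerisation of the cis-formyl group before ring closure. Fallback without umpolung, from 26 back to 28: double Wittig methylenation of 26 (Ph3P=CH2) would give the 8,9-divinyl compound F1. Ring-closing metathesis with the second-generation Grubbs catalyst would form the C8=C9 cyclohexene F2. Dihydroxylation (OsO4 cat., NMO) would give the 8,9-diol F3. Double oxidation (DMSO, (CF3CO)2O, then Et3N) would then deliver dione 28.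

2. Step 15. The sigmatropic shift may show poor facial selectivity (aryl delivered syn to the cyclopropyl group), or the product may undergo the abnormal rearrangement at 185 °C. Fallback that fixes C10 first and C1 last by a forced cis ring fusion, from 17 back to 24:
   - Dehydrogenation of 17 (IBX, DMSO, 65 °C) would give the C1–C2 enone F4, and iodination (I2, pyridine) the 2-iodoenone F5.
   - Iodination of 20 (NIS) would give the 3'-iodide F6, and borylation (B2pin2, PdCl2(dppf), KOAc) the 3'-pinacolboronate F7.
   - Suzuki–Miyaura coupling of F5 with F7 (Pd(PPh3)4, K3PO4) would give the 2-aryl enone F8.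
   - Dimethylsulfonium methylide (Me3SI, KN(SiMe3)2) should add its carbon to the C10 carbonyl from the face opposite the cyclopropyl group to give the spiro-epoxide F9. The neighbouring phenoxide would open it at C10 with inversion to the 1,2-unsaturated dihydrobenzofuran F10.
   - Ionic hydrogenation (Et3SiH, CF3CO2H) via the benzylic C1 cation can only give the cis-fused 24.

3. Step 16. The epoxide may form on the face that blocks backside attack by the phenol, so that closure has to pass through a tertiary C10 cation, which may instead undergo a hydride shift to an aldehyde or a skeletal shift. Fallback by alkoxymercuration, from 22 back to 24: Hg(O2CCF3)2 in THF adds reversibly to the alkene and only the mercurinium ion anti to the phenol can be captured (5-exo) to give the C9 organomercurial F11. Oxidative demercuration (NaBH4, O2, DMF) would replace mercury by hydroxyl to give 24.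

**Further compounds**
F1 | step 19 | 8,9-divinyl compound (vinyl on C10 and on C7) | CC(=O)c2c(O)cc(OC)c3c2O[C@]2(C=C)[C@@](C)([C@H]4[C@@H](C=C)C4(C)C)[C@H](C)CC[C@H]32
F2 | step 19 | ring A cyclohexene (C8=C9) | CC(=O)c2c(O)cc(OC)c3c2O[C@]24C=C[C@@H]5[C@@H](C5(C)C)[C@@]2(C)[C@H](C)CC[C@H]34
F3 | step 19 | 8,9-diol (cis, either face) | CC(=O)c2c(O)cc(OC)c3c2O[C@]24C(O)C(O)[C@@H]5[C@@H](C5(C)C)[C@@]2(C)[C@H](C)CC[C@H]34
F4 | step 15 | C1–C2 enone from 17 | CC(C)(C)[Si](c1ccccc1)(c1ccccc1)OC[C@@H]1[C@@H](C1(C)C)[C@@]2(C)[C@H](C)CC=CC2=O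
F5 | step 15 | 2-iodoenone (iodine on C1) | CC(C)(C)[Si](c1ccccc1)(c1ccccc1)OC[C@@H]1[C@@H](C1(C)C)[C@@]2(C)[C@H](C)CC=C(I)C2=O
F6 | step 15 | 3'-iodo-2',6'-dihydroxy-4'-methoxyacetophenone | CC(=O)c1c(O)cc(OC)c(I)c1O
F7 | step 15 | 3'-pinacolboronate of 20 | CC(=O)c1c(O)cc(OC)c(B2OC(C)(C)C(C)(C)O2)c1O
F8 | step 15 | 2-aryl enone (aryl on C1) | CC(C)(C)[Si](c1ccccc1)(c1ccccc1)OC[C@@H]1[C@@H](C1(C)C)[C@@]2(C)[C@H](C)CC=C(c3c(O)c(C(C)=O)c(O)cc3OC)C2=O
F9 | step 15 | spiro-epoxide at C10 of F8 | CC(C)(C)[Si](c1ccccc1)(c1ccccc1)OC[C@@H]1[C@@H](C1(C)C)[C@@]2(C)[C@H](C)CC=C(c3c(O)c(C(C)=O)c(O)cc3OC)C24CO4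
F10 | step 15 | 1,2-unsaturated dihydrobenzofuran (C1=C2, C9 hydroxymethyl) | CC(=O)c2c(O)cc(OC)c3c2O[C@]2(CO)[C@@](C)([C@H]4[C@@H](CO[Si](c5ccccc5)(c5ccccc5)C(C)(C)C)C4(C)C)[C@H](C)CC=C32
F11 | step 16 | C9 organomercurial trifluoroacetate | CC(=O)c2c(O)cc(OC)c3c2O[C@]2(C[Hg]OC(=O)C(F)(F)F)[C@@](C)([C@H]4[C@@H](CO[Si](c5ccccc5)(c5ccccc5)C(C)(C)C)C4(C)C)[C@H](C)CC[C@H]32
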